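**Plan** (flavanone numbering: O1, C2, C3, C4, C4a, C5–C8, C8a; ring A = phloroglucinol ring, ring B = anisyl ring, ring C = pyranone ring)

- Retrosynthesis: the two methoxymethyl (MOM) ethers on O5 and O7 are cut first. Then both ring C bonds, O1–C2 and C4–C4a, are cut together, which leads to an isomer of the protected flavanone, the aryl (E)-4-methoxycinnamate with the acyl group on O1. Then the ester bond, the C8–prenyl bond (aromatic Claisen) and the C8a–O1 bond (C–H borylation/oxidation) are cut, back to 2-methylresorcinol.
- Forward: ring A is bought with its methyl group and two oxygens. O1 is added, the C5 unit is carried from O1 to C8, ring B arrives with the cinnamoyl group on O1, and ring C is closed last in one flask by a photo-Fries acyl shift followed by an oxa-Michael closure.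
- Enabling feature: O1 and the carbonyl carbon C4 of ring C sit on the neighbouring ring A carbons C8a and C4a. C4a is the only ring A carbon that bears hydrogen, and O1 is the only ring A oxygen left unprotected. An acyl group parked on O1 can therefore land only on C4a, and the freed O1–H then lies six atoms from C2 of the new enone.
- Stereochemistry: the single stereocentre C2 (S) is set in the key step by a bifunctional cinchona amine–thiourea catalyst that delivers O1 to the Si face of C2. The final deprotection is run in dilute acid, where the flavanone ring should not open.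

Key step: step 7

Assumption: the pseudoenantiomer of the amine–thiourea is chosen so that it directs O1 to the Si face of C2.

**Step 1**
Reactants: 1 2-methylresorcinol (2-methylbenzene-1,3-diol)
Product: 2 1,3-bis(methoxymethoxy)-2-methylbenzene
Conditions: MOMCl, i-Pr2NEt, CH2Cl2, 0 °C to rt
Reagents that add atoms: chloromethyl methyl ether, COCCl
Why: Williamson-type O-alkylation of both phenols with the reactive α-chloro ether gives acetal ethers that should tolerate the base, the iridium catalyst, the heat and the light of the later steps and leave under mild acid at the end.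

**Step 2**
Reactants: 2 1,3-bis(methoxymethoxy)-2-methylbenzene
Product: 4 3,5-bis(methoxymethoxy)-4-methylphenol, via arylboronic pinacol ester 3 (not isolated)
Conditions: [Ir(OMe)(cod)]2 (cat.), 4,4'-di-tert-butyl-2,2'-bipyridine (cat.), B2pin2 (0.55 equiv), cyclohexane, 80 °C; then THF, aq. NaOH, 30% H2O2, 0 °C
Reagents that add atoms: hydrogen peroxide, OO (oxygen of the new hydroxyl of 4); bis(pinacolato)diboron, CC1(C)OB(OC1(C)C)B1OC(C)(C)C(C)(C)O1 (boryl group of 3 only)
Why: Iridium-catalysed aromatic C–H borylation is governed by sterics and takes the only ring hydrogen without an ortho neighbour (para to the methyl group), and basic peroxide oxidation replaces boron by hydroxyl at the same carbon, so that the new oxygen, the future O1, is the only free hydroxyl and is flanked by two equivalent C–H positions.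

**Step 3**
Reactants: 4 3,5-bis(methoxymethoxy)-4-methylphenol; 5 3-chloro-3-methylbut-1-yne
Product: 6 1,3-bis(methoxymethoxy)-2-methyl-5-[(2-methylbut-3-yn-2-yl)oxy]benzene
Conditions: DBU, CuCl2·2H2O (cat.), MeCN, 0 °C
Reagents that add atoms: none
Why: Copper-catalysed O-alkylation of a phenol by a tertiary propargylic chloride proceeds through a copper-stabilised propargylic cation and should give the 1,1-dimethylpropargyl aryl ether, the base-stable MOM ethers being untouched.

**Step 4**
Reactants: 6 1,3-bis(methoxymethoxy)-2-methyl-5-[(2-methylbut-3-yn-2-yl)oxy]benzene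
Product: 7 1,3-bis(methoxymethoxy)-2-methyl-5-[(2-methylbut-3-en-2-yl)oxy]benzene
Conditions: H2 (1 atm), Pd/CaCO3 poisoned with Pb(OAc)2, quinoline, EtOAc, rt
Reagents that add atoms: none
Why: Semihydrogenation of the terminal alkyne over lead-poisoned palladium should stop at the alkene, which gives the 1,1-dimethylallyl ether needed for the sigmatropic shift.

**Step 5**
Reactants: 7 1,3-bis(methoxymethoxy)-2-methyl-5-[(2-methylbut-3-en-2-yl)oxy]benzene
Product: 9 3,5-bis(methoxymethoxy)-4-methyl-2-(3-methylbut-2-en-1-yl)phenol, via ortho-dienone 8 (not isolated)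
Conditions: N,N-diethylaniline, 120 °C
Reagents that add atoms: none
Why: Aromatic Claisen rearrangement: the [3,3] shift bonds the terminal CH2 of the 1,1-dimethylallyl group to an ortho carbon (the two are equivalent and the para carbon is blocked by methyl) and enolisation of dienone 8 should give the phenol with a normal prenyl group beside the free hydroxyl, which is the O1/C8 relationship of the target.

**Step 6**
Reactants: 9 3,5-bis(methoxymethoxy)-4-methyl-2-(3-methylbut-2-en-1-yl)phenol; 10 (E)-3-(4-methoxyphenyl)prop-2-enoyl chloride (4-methoxycinnamoyl chloride)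
Product: 11 3,5-bis(methoxymethoxy)-4-methyl-2-(3-methylbut-2-en-1-yl)phenyl (E)-3-(4-methoxyphenyl)prop-2-enoate
Conditions: Et3N, DMAP (cat.), CH2Cl2, 0 °C to rt
Reagents that add atoms: none
Why: Acylation of the single free hydroxyl by the acid chloride under DMAP catalysis (Steglich-type acyl transfer) parks the ring B–C3 unit on O1 with its (E) double bond intact.

**Step 7**
Reactants: 11 3,5-bis(methoxymethoxy)-4-methyl-2-(3-methylbut-2-en-1-yl)phenyl (E)-3-(4-methoxyphenyl)prop-2-enoate
Product: 14 (2S)-2-(4-methoxyphenyl)-5,7-bis(methoxymethoxy)-6-methyl-8-(3-methylbut-2-en-1-yl)-2,3-dihydro-4H-chromen-4-one, via acyl dienone 12 (not isolated), via 2'-hydroxychalcone 13 (not isolated)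
Conditions: hν (300 nm, Pyrex), degassed benzene (2 mM), rt; then in the dark, solvent changed to toluene, quinidine- or quinine-derived 3,5-bis(trifluoromethyl)phenyl thiourea (9-amino-9-deoxy-epi-cinchona alkaloid type, 10 mol%) of the handedness required for (2S), −20 °C
Reagents that add atoms: none
Why: Excitation of the aryl ester cleaves the O1–acyl bond to a caged phenoxyl/4-methoxycinnamoyl radical pair that recombines at C4a, the only unsubstituted carbon of ring A (the other ortho carbon carries the prenyl group and the para carbon the methyl group, so recombination there is unproductive and reversible), and enolisation of acyl dienone 12 gives the chelated 2'-hydroxychalcone 13, a photo-Fries rearrangement of the kind known for aryl cinnamates. In the dark the bifunctional cinchona thiourea then closes ring C by a 6-endo-trig oxa-Michael addition of O1–H to C2, the closest known reaction type being the amine–thiourea-catalysed cyclisation of 2'-hydroxychalcones to flavanones. The new stereocentre C2 is controlled by the catalyst alone: the quinuclidine nitrogen activates O1–H while the thiourea binds the C4 carbonyl, so that O1 is delivered to the Si face of C2, which corresponds to (2S). Regioselectivity needs no reagent control, because O1 is the only free hydroxyl (the oxygens at C5 and C7 are MOM ethers) and it is the oxygen that carried the acyl group, so the ring oxygen must end next to the prenyl-bearing C8. The MOM ether ortho to the carbonyl twists the enone out of the ring plane, which should make the closure fast and practically irreversible at low temperature so that the kinetic enantiomer preference is kept, and neither stage touches the MOM ethers or the prenyl double bond.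

**Step 8**
Reactants: 14 (2S)-2-(4-methoxyphenyl)-5,7-bis(methoxymethoxy)-6-methyl-8-(3-methylbut-2-en-1-yl)-2,3-dihydro-4H-chromen-4-one
Product: 15 (2S)-5,7-dihydroxy-2-(4-methoxyphenyl)-6-methyl-8-(3-methylbut-2-en-1-yl)-2,3-dihydro-4H-chromen-4-one
Conditions: HCl (1.25 M in MeOH), 40 °C
Reagents that add atoms: none
Why: Acid-catalysed solvolysis of the two aryl MOM acetals in methanol (the C5 ether, peri to the carbonyl, should go first) frees both hydroxyls, while the aryl methyl ether, the prenyl double bond and the C2 centre should survive dilute acid at moderate temperature because ring opening of a flavanone to the chalcone needs base.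

**Compound list**

1 | 2-methylresorcinol | Cc1c(O)cccc1O | starting material
2 | 1,3-bis(methoxymethoxy)-2-methylbenzene | COCOc1cccc(OCOC)c1C | intermediate
3 | 2-[3,5-bis(methoxymethoxy)-4-methylphenyl]-4,4,5,5-tetramethyl-1,3,2-dioxaborolane | COCOc1cc(B2OC(C)(C)C(C)(C)O2)cc(OCOC)c1C | intermediate (not isolated)
4 | 3,5-bis(methoxymethoxy)-4-methylphenol | COCOc1cc(O)cc(OCOC)c1C | intermediate
5 | 3-chloro-3-methylbut-1-yne | CC(C)(Cl)C#C | starting material
6 | 1,3-bis(methoxymethoxy)-2-methyl-5-[(2-methylbut-3-yn-2-yl)oxy]benzene | COCOc1cc(OC(C)(C)C#C)cc(OCOC)c1C | intermediate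
7 | 1,3-bis(methoxymethoxy)-2-methyl-5-[(2-methylbut-3-en-2-yl)oxy]benzene | COCOc1cc(OC(C)(C)C=C)cc(OCOC)c1C | intermediate
8 | 3,5-bis(methoxymethoxy)-4-methyl-6-(3-methylbut-2-en-1-yl)cyclohexa-2,4-dien-1-one (racemic) | O=C1C=C(OCOC)C(C)=C(OCOC)C1CC=C(C)C | intermediate (not isolated)
9 | 3,5-bis(methoxymethoxy)-4-methyl-2-(3-methylbut-2-en-1-yl)phenol | COCOc1cc(O)c(CC=C(C)C)c(OCOC)c1C | intermediate
10 | (E)-3-(4-methoxyphenyl)prop-2-enoyl chloride | COc1ccc(/C=C/C(=O)Cl)cc1 | starting material
11 | 3,5-bis(methoxymethoxy)-4-methyl-2-(3-methylbut-2-en-1-yl)phenyl (E)-3-(4-methoxyphenyl)prop-2-enoate | COc1ccc(/C=C/C(=O)Oc2cc(OCOC)c(C)c(OCOC)c2CC=C(C)C)cc1 | intermediate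
12 | 6-[(E)-3-(4-methoxyphenyl)prop-2-enoyl]-3,5-bis(methoxymethoxy)-4-methyl-2-(3-methylbut-2-en-1-yl)cyclohexa-2,4-dien-1-one (racemic) | O=C1C(CC=C(C)C)=C(OCOC)C(C)=C(OCOC)C1C(=O)/C=C/c1ccc(OC)cc1 | intermediate (not isolated)
13 | (E)-1-[2-hydroxy-4,6-bis(methoxymethoxy)-5-methyl-3-(3-methylbut-2-en-1-yl)phenyl]-3-(4-methoxyphenyl)prop-2-en-1-one | COc1ccc(/C=C/C(=O)c2c(O)c(CC=C(C)C)c(OCOC)c(C)c2OCOC)cc1 | intermediate (not isolated)
14 | (2S)-2-(4-methoxyphenyl)-5,7-bis(methoxymethoxy)-6-methyl-8-(3-methylbut-2-en-1-yl)-2,3-dihydro-4H-chromen-4-one | COc1ccc([C@@H]2CC(=O)c3c(OCOC)c(C)c(OCOC)c(CC=C(C)C)c3O2)cc1 | intermediate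
15 | (2S)-5,7-dihydroxy-2-(4-methoxyphenyl)-6-methyl-8-(3-methylbut-2-en-1-yl)-2,3-dihydro-4H-chromen-4-one | COc1ccc([C@@H]2CC(=O)c3c(O)c(C)c(O)c(CC=C(C)C)c3O2)cc1 | target

**Step count and risks**

Total step count: 8. Longest linear sequence: 8 steps (1 to 15).

Steps most likely to fail:

1. Step 7. The acyl shift may be inefficient because E/Z isomerisation of the cinnamoyl chromophore drains the excitation; light-induced dimerisation or a racemic photocyclisation of the chalcone may compete; and facial control in the closure by a hindered phenol may be insufficient. The fallback sets out from phenol 9 and comes back at 14, with the stereocentre set by a conjugate arylation instead of the ring closure. Magnesium-mediated ortho-formylation of 9 (MgCl2, Et3N, paraformaldehyde, MeCN, reflux) should give 2-hydroxy-4,6-bis(methoxymethoxy)-5-methyl-3-(3-methylbut-2-en-1-yl)benzaldehyde F1. Addition of MeMgBr (excess, THF, 0 °C) should give the benzylic alcohol F2, and oxidation with MnO2 (CH2Cl2, rt) the 2-hydroxyacetophenone F3. Condensation with N,N-dimethylformamide dimethyl acetal (toluene, 90 °C) should give the enaminone F4, which on silica gel or in dilute AcOH should close to 5,7-bis(methoxymethoxy)-6-methyl-8-(3-methylbut-2-en-1-yl)chromone F5. Enantioselective 1,4-addition of 4-methoxyphenylboronic acid under a divalent palladium catalyst (Pd(OCOCF3)2, the enantiomer of the tert-butyl pyridine-oxazoline ligand that gives (2S), NH4PF6, water, 1,2-dichloroethane, 60 °C) should then give 14.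

2. Step 8. The hydroxyl freed at C7 may add to the prenyl double bond under acid (chroman formation), and slow acid-induced opening and reclosure at C2 may erode the enantiomeric purity. The fallback sets out from 14 and comes back at 15 by silyl transfer in an aprotic medium instead of protic solvolysis. Me3SiOTf and 2,2'-bipyridyl in MeCN at 0 °C should exchange both MOM groups for trimethylsilyl groups to give (2S)-2-(4-methoxyphenyl)-6-methyl-8-(3-methylbut-2-en-1-yl)-5,7-bis(trimethylsilyloxy)-2,3-dihydro-4H-chromen-4-one F6, which water/MeOH at rt should hydrolyse to 15.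

3. Step 4. Over-reduction of the alkyne to the saturated ether, or hydrogenolysis of the tertiary propargylic C–O bond, may occur. The fallback sets out from phenol 4 and comes back at 7, so that steps 3 and 4 are both bypassed by an allylic etherification. tert-Butyl (2-methylbut-3-en-2-yl) carbonate F7 (from 2-methylbut-3-en-2-ol, n-BuLi and Boc2O) and a zerovalent palladium catalyst, Pd(PPh3)4, in THF at 0 °C should give the tertiary ether 7 by kinetic attack of the phenoxide on the more substituted end of the 1,1-dimethylallyl palladium intermediate.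

**Further compounds**

F1 | step 7 | 2-hydroxy-4,6-bis(methoxymethoxy)-5-methyl-3-(3-methylbut-2-en-1-yl)benzaldehyde | O=Cc1c(O)c(CC=C(C)C)c(OCOC)c(C)c1OCOC
F2 | step 7 | 1-[2-hydroxy-4,6-bis(methoxymethoxy)-5-methyl-3-(3-methylbut-2-en-1-yl)phenyl]ethan-1-ol (racemic) | CC(O)c1c(O)c(CC=C(C)C)c(OCOC)c(C)c1OCOC
F3 | step 7 | 1-[2-hydroxy-4,6-bis(methoxymethoxy)-5-methyl-3-(3-methylbut-2-en-1-yl)phenyl]ethan-1-one | CC(=O)c1c(O)c(CC=C(C)C)c(OCOC)c(C)c1OCOC
F4 | step 7 | (E)-3-(dimethylamino)-1-[2-hydroxy-4,6-bis(methoxymethoxy)-5-methyl-3-(3-methylbut-2-en-1-yl)phenyl]prop-2-en-1-one | CN(C)/C=C/C(=O)c1c(O)c(CC=C(C)C)c(OCOC)c(C)c1OCOC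
F5 | step 7 | 5,7-bis(methoxymethoxy)-6-methyl-8-(3-methylbut-2-en-1-yl)-4H-chromen-4-one | O=c1ccoc2c(CC=C(C)C)c(OCOC)c(C)c(OCOC)c12
F6 | step 8 | (2S)-2-(4-methoxyphenyl)-6-methyl-8-(3-methylbut-2-en-1-yl)-5,7-bis(trimethylsilyloxy)-2,3-dihydro-4H-chromen-4-one | COc1ccc([C@@H]2CC(=O)c3c(O[Si](C)(C)C)c(C)c(O[Si](C)(C)C)c(CC=C(C)C)c3O2)cc1
F7 | step 4 | tert-butyl (2-methylbut-3-en-2-yl) carbonate | CC(C)(C)OC(=O)OC(C)(C)C=C
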